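**Plan**

1. Retrosynthesis first exchanges the C3 formyl / C2 hydroxymethyl pair for a C2 formyl / C3 silyloxymethyl pair (redox and protecting-group steps only), then opens ring B at C1–C2.
2. The cut is possible because C1 carries a 4-hydroxyaryl group, so it becomes the exocyclic carbon of a para-quinone methide once the benzhydrol ionises, and C2 is the α-carbon of an aldehyde whose C3=C4 bond is conjugated to the dimethoxybenzo ring A, i.e. a dienamine under amine catalysis.
3. The open-chain enal is cut further at aryl–C1 (aryllithium plus O-silylvanillin) and at C4–C3 (benzylzinc plus a (Z)-iodoalkene from 2-butyne-1,4-diol).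
4. Forward order: C4 unit (steps 1–2), benzyl–alkenyl coupling and oxidation-level adjustment (3–5), benzhydrol formation and unmasking (6–8), closure of ring B (9), then reduction, silyl differentiation, allylic oxidation and desilylation (10–14).
5. C2 is set by the chiral amine catalyst in step 9 and C1 by relay (trans) in the same cyclic transition state; the C2 aldehyde is reduced at once and no later step touches either centre.

Key step: step 9

Assumption 1: atoms are numbered as in a 1-aryl-1,2-dihydronaphthalene (C1 aryl-bearing, C2 hydroxymethyl-bearing, C3 formyl-bearing, C4 vinylic CH); in this numbering the target is (1S,2R), trans.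
Assumption 2: the alkene geometry of the open-chain enal and its carbinol configuration are both erased in step 9 (dienamine formation, ionisation), so neither is controlled. The (R)-catalyst is assigned from the usual steric-shielding model of diarylprolinol silyl ether enamines.

**Route**

Step 1
Reactants: 1 2-butyne-1,4-diol
Product: 2 4-(tert-butyldimethylsilyloxy)but-2-yn-1-ol
Conditions: NaH (1.0 equiv), THF, 0 °C to rt; TBSCl (1.0 equiv), rt
Reagents that add atoms: tert-butyldimethylsilyl chloride (TBSCl), CC(C)(C)[Si](C)(C)Cl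
Why: Monosilylation of a symmetrical diol through its sparingly soluble monosodium alkoxide should stop at the monoether.

Step 2
Reactants: 2 4-(tert-butyldimethylsilyloxy)but-2-yn-1-ol
Product: 4 (Z)-4-(tert-butyldimethylsilyloxy)-3-iodobut-2-en-1-ol, via cyclic alkenylalanate 3 (not isolated)
Conditions: Red-Al (1.5 equiv), THF, 0 °C to rt; then I2, THF, –78 to 0 °C
Reagents that add atoms: iodine, II
Why: Hydroxyl-directed trans-hydroalumination of the propargylic alcohol places hydride on C2 and aluminium on C3 in a five-membered alanate, and iodinolysis with retention should give the (Z)-3-iodoallylic alcohol as one regio- and stereoisomer.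

Step 3
Reactants: 5 2-bromo-4,5-dimethoxybenzyl bromide; 4 (Z)-4-(tert-butyldimethylsilyloxy)-3-iodobut-2-en-1-ol
Product: 7 (E)-4-(2-bromo-4,5-dimethoxyphenyl)-3-[(tert-butyldimethylsilyloxy)methyl]but-2-en-1-ol, via benzylzinc bromide 6 (not isolated)
Conditions: 5, Zn dust, LiCl, THF, 0 °C to rt (slow addition); then 4 (limiting, 6 in 1.8-fold excess), Pd(PPh3)4 (5 mol%), THF, rt
Reagents that add atoms: none
Why: Zinc inserts only into the benzylic C–Br bond, and Negishi coupling of the benzylzinc halide with the alkenyl iodide proceeds at room temperature with retention of alkene geometry, much faster than oxidative addition into the electron-rich aryl bromide, and tolerates the free hydroxyl.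

Step 4
Reactants: 7 (E)-4-(2-bromo-4,5-dimethoxyphenyl)-3-[(tert-butyldimethylsilyloxy)methyl]but-2-en-1-ol
Product: 8 (E)-4-(2-bromo-4,5-dimethoxyphenyl)-3-[(tert-butyldimethylsilyloxy)methyl]but-2-enal
Conditions: activated MnO2 (15 equiv), CH2Cl2, rt
Reagents that add atoms: none
Why: Activated manganese dioxide oxidises primary allylic alcohols to enals and leaves the silyl ether and aryl bromide alone; any E/Z drift is of no consequence.

Step 5
Reactants: 8 (E)-4-(2-bromo-4,5-dimethoxyphenyl)-3-[(tert-butyldimethylsilyloxy)methyl]but-2-enal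
Product: 9 (E)-4-(2-bromo-4,5-dimethoxyphenyl)-3-[(tert-butyldimethylsilyloxy)methyl]but-2-enal dimethyl acetal
Conditions: HC(OMe)3 (3 equiv), PPTS (5 mol%), MeOH, rt; Et3N quench
Reagents that add atoms: trimethyl orthoformate, COC(OC)OC
Why: Acid-catalysed acetalisation with the orthoformate as water scavenger masks the enal for the organolithium step, and the weak acid should leave the primary TBS ether intact.

Step 6
Reactants: 10 vanillin
Product: 11 4-(tert-butyldimethylsilyloxy)-3-methoxybenzaldehyde
Conditions: TBSCl (1.1 equiv), imidazole, CH2Cl2, rt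
Reagents that add atoms: tert-butyldimethylsilyl chloride (TBSCl), CC(C)(C)[Si](C)(C)Cl
Why: Routine phenol silylation gives an aryl silyl ether that survives aryllithium addition and can later be removed by mild base without loss of the alkyl TBS ether.

Step 7
Reactants: 9 (E)-4-(2-bromo-4,5-dimethoxyphenyl)-3-[(tert-butyldimethylsilyloxy)methyl]but-2-enal dimethyl acetal; 11 4-(tert-butyldimethylsilyloxy)-3-methoxybenzaldehyde
Product: 13 [4-(tert-butyldimethylsilyloxy)-3-methoxyphenyl][2-[(E)-2-[(tert-butyldimethylsilyloxy)methyl]-4,4-dimethoxybut-2-enyl]-4,5-dimethoxyphenyl]methanol (racemic carbinol), via aryllithium 12 (not isolated)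
Conditions: n-BuLi (1.05 equiv), THF, –78 °C; then 11 (1.1 equiv), –78 to –40 °C; H2O
Reagents that add atoms: none
Why: Bromine–lithium exchange on the aryl bromide is faster at –78 °C than deprotonation of the benzylic/allylic CH2, and 1,2-addition of the aryllithium to the aldehyde gives the benzhydrol, whose configuration does not matter.

Step 8
Reactants: 13 [4-(tert-butyldimethylsilyloxy)-3-methoxyphenyl][2-[(E)-2-[(tert-butyldimethylsilyloxy)methyl]-4,4-dimethoxybut-2-enyl]-4,5-dimethoxyphenyl]methanol
Product: 15 (E)-3-[(tert-butyldimethylsilyloxy)methyl]-4-[2-[hydroxy(4-hydroxy-3-methoxyphenyl)methyl]-4,5-dimethoxyphenyl]but-2-enal (racemic carbinol), via phenol acetal 14 (not isolated)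
Conditions: K2CO3, MeOH, rt; then PPTS (10 mol%), acetone/H2O (10:1), 0 °C to rt
Reagents that add atoms: water, O
Why: Base-catalysed methanolysis cleaves aryl silyl ethers far faster than alkyl silyl ethers, and the allylic dimethyl acetal hydrolyses under acid too weak to cleave the primary TBS ether, while ionisation of the benzhydrol in the aqueous medium only returns the carbinol.

Step 9
Reactants: 15 (E)-3-[(tert-butyldimethylsilyloxy)methyl]-4-[2-[hydroxy(4-hydroxy-3-methoxyphenyl)methyl]-4,5-dimethoxyphenyl]but-2-enal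
Product: 17 (1S,2R)-3-[(tert-butyldimethylsilyloxy)methyl]-1-(4-hydroxy-3-methoxyphenyl)-6,7-dimethoxy-1,2-dihydronaphthalene-2-carbaldehyde, via dienamine quinone methide 16 (not isolated)
Conditions: (R)-α,α-diphenylprolinol trimethylsilyl ether (20 mol%), (PhO)2P(O)OH (30 mol%), CHCl3 (0.02 M), 0 °C to rt; crude product taken directly into step 10
Reagents that add atoms: none
Why: Proposed new method: the enal condenses with the secondary amine to an iminium ion that loses a benzylic C4 proton to give the aryl-conjugated dienamine, the acid dehydrates the 4-hydroxybenzhydrol so that the dienamine para-quinone methide 16 results, the dienamine α-carbon C2 adds to the methide carbon C1 in a 1,6-sense with rearomatisation of the phenol, and the water set free hydrolyses the β,γ-unsaturated iminium ion to 17 and the catalyst. The closest known reaction type is the intermolecular amine-catalysed α-alkylation of aldehydes and enals (enamine and dienamine activation) by para-quinone methides and benzhydryl cations, of which this is the intramolecular dienamine variant. Ring B closes in a 6-(enolexo)-exo-trig mode, the enamine C=C and the methide C=C both lying outside the new ring and C3=C4 staying inside it. C2 is set by the catalyst, whose (R)-configured diphenyl(silyloxy)methyl group shields the Si face of the s-trans (E)-enamine so that C1 bonds to the Re face (2R); C1 is set by relay in the sofa-like transition state, where the quinoid ring sits pseudo-axial and anti to the enamine carbon, which should give the trans (1S,2R) product from either carbinol epimer. The step needs α- over γ-attack, benzylic over CH2OSi γ-deprotonation and cyclisation over oligomerisation: γ-attack at C4 would demand a four-membered ring, only the benzylic dienamine is conjugated with the dimethoxyarene, and high dilution plus the reversible hydration of the methide favour the intramolecular path. The free phenol of 15 is what makes C1 a neutral, strongly electrophilic methide under mild acid.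

Step 10
Reactants: 17 (1S,2R)-3-[(tert-butyldimethylsilyloxy)methyl]-1-(4-hydroxy-3-methoxyphenyl)-6,7-dimethoxy-1,2-dihydronaphthalene-2-carbaldehyde
Product: 18 [(1S,2R)-3-[(tert-butyldimethylsilyloxy)methyl]-1-(4-hydroxy-3-methoxyphenyl)-6,7-dimethoxy-1,2-dihydronaphthalen-2-yl]methanol
Conditions: NaBH4, MeOH/CH2Cl2, 0 °C
Reagents that add atoms: none
Why: Borohydride reduction of the aldehyde is fast at 0 °C and removes the acidic α-formyl hydrogen, so C2 can no longer epimerise and the C3=C4 bond can no longer migrate.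

Step 11
Reactants: 18 [(1S,2R)-3-[(tert-butyldimethylsilyloxy)methyl]-1-(4-hydroxy-3-methoxyphenyl)-6,7-dimethoxy-1,2-dihydronaphthalen-2-yl]methanol
Product: 19 (1S,2R)-3-[(tert-butyldimethylsilyloxy)methyl]-2-[(tert-butyldiphenylsilyloxy)methyl]-1-[4-(tert-butyldiphenylsilyloxy)-3-methoxyphenyl]-6,7-dimethoxy-1,2-dihydronaphthalene
Conditions: TBDPSCl (2.5 equiv), imidazole, DMAP (cat.), DMF, rt
Reagents that add atoms: tert-butyldiphenylsilyl chloride (TBDPSCl), CC(C)(C)[Si](Cl)(c1ccccc1)c1ccccc1
Why: Silylation of the phenol and the primary alcohol with the more robust TBDPS group differentiates them from the C3 TBS ether and blocks lactol/lactone formation and phenol oxidation in the later MnO2 step.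

Step 12
Reactants: 19 (1S,2R)-3-[(tert-butyldimethylsilyloxy)methyl]-2-[(tert-butyldiphenylsilyloxy)methyl]-1-[4-(tert-butyldiphenylsilyloxy)-3-methoxyphenyl]-6,7-dimethoxy-1,2-dihydronaphthalene
Product: 20 [(1S,2R)-2-[(tert-butyldiphenylsilyloxy)methyl]-1-[4-(tert-butyldiphenylsilyloxy)-3-methoxyphenyl]-6,7-dimethoxy-1,2-dihydronaphthalen-3-yl]methanol
Conditions: HF·pyridine, pyridine, THF, 0 °C to rt
Reagents that add atoms: none
Why: Under buffered HF a primary TBS ether is cleaved much faster than primary or aryl TBDPS ethers, a standard selective desilylation that avoids the protic acid a cinnamyl-type alcohol would not tolerate.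

Step 13
Reactants: 20 [(1S,2R)-2-[(tert-butyldiphenylsilyloxy)methyl]-1-[4-(tert-butyldiphenylsilyloxy)-3-methoxyphenyl]-6,7-dimethoxy-1,2-dihydronaphthalen-3-yl]methanol
Product: 21 (1S,2R)-2-[(tert-butyldiphenylsilyloxy)methyl]-1-[4-(tert-butyldiphenylsilyloxy)-3-methoxyphenyl]-6,7-dimethoxy-1,2-dihydronaphthalene-3-carbaldehyde
Conditions: activated MnO2 (15 equiv), CH2Cl2, rt, short reaction time
Reagents that add atoms: none
Why: Manganese dioxide oxidation of the cinnamyl-type allylic alcohol gives the aryl-conjugated enal, and with the neighbouring hydroxymethyl group silylated no lactol can form and over-oxidise.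

Step 14
Reactants: 21 (1S,2R)-2-[(tert-butyldiphenylsilyloxy)methyl]-1-[4-(tert-butyldiphenylsilyloxy)-3-methoxyphenyl]-6,7-dimethoxy-1,2-dihydronaphthalene-3-carbaldehyde
Product: 22 (1S,2R)-1-(4-hydroxy-3-methoxyphenyl)-2-(hydroxymethyl)-6,7-dimethoxy-1,2-dihydronaphthalene-3-carbaldehyde
Conditions: TBAF (2.5 equiv), AcOH (2.5 equiv), THF, 0 °C to rt
Reagents that add atoms: none
Why: Fluoride cleaves the aryl and the primary TBDPS ether, the acetic acid buffer keeps the enal and phenol away from basic side reactions, and neither C1–H nor C2–H is acidic enough to epimerise.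

**Compound list**

1 | 2-butyne-1,4-diol | OCC#CCO | starting material
2 | 4-(tert-butyldimethylsilyloxy)but-2-yn-1-ol | OCC#CCO[Si](C)(C)C(C)(C)C | intermediate
3 | sodium cyclic alkenylalanate from 2 (five-membered O–Al–C=C chelate, two 2-methoxyethoxy ligands on Al; formed in the flask) | [Na+].COCCO[Al-]1(OCCOC)OCC=C1CO[Si](C)(C)C(C)(C)C | intermediate
4 | (Z)-4-(tert-butyldimethylsilyloxy)-3-iodobut-2-en-1-ol | OC/C=C(\I)CO[Si](C)(C)C(C)(C)C | intermediate
5 | 2-bromo-4,5-dimethoxybenzyl bromide | COc1cc(Br)c(CBr)cc1OC | starting material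
6 | (2-bromo-4,5-dimethoxybenzyl)zinc bromide (formed in the flask) | COc1cc(Br)c(C[Zn]Br)cc1OC | intermediate
7 | (E)-4-(2-bromo-4,5-dimethoxyphenyl)-3-[(tert-butyldimethylsilyloxy)methyl]but-2-en-1-ol | OC/C=C(/CO[Si](C)(C)C(C)(C)C)Cc1cc(OC)c(OC)cc1Br | intermediate
8 | (E)-4-(2-bromo-4,5-dimethoxyphenyl)-3-[(tert-butyldimethylsilyloxy)methyl]but-2-enal | O=C/C=C(/CO[Si](C)(C)C(C)(C)C)Cc1cc(OC)c(OC)cc1Br | intermediate
9 | (E)-4-(2-bromo-4,5-dimethoxyphenyl)-3-[(tert-butyldimethylsilyloxy)methyl]but-2-enal dimethyl acetal | COC(OC)/C=C(/CO[Si](C)(C)C(C)(C)C)Cc1cc(OC)c(OC)cc1Br | intermediate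
10 | vanillin | COc1cc(C=O)ccc1O | starting material
11 | 4-(tert-butyldimethylsilyloxy)-3-methoxybenzaldehyde | COc1cc(C=O)ccc1O[Si](C)(C)C(C)(C)C | intermediate
12 | [2-[(E)-2-[(tert-butyldimethylsilyloxy)methyl]-4,4-dimethoxybut-2-enyl]-4,5-dimethoxyphenyl]lithium (formed in the flask) | COC(OC)/C=C(/CO[Si](C)(C)C(C)(C)C)Cc1cc(OC)c(OC)cc1[Li] | intermediate
13 | [4-(tert-butyldimethylsilyloxy)-3-methoxyphenyl][2-[(E)-2-[(tert-butyldimethylsilyloxy)methyl]-4,4-dimethoxybut-2-enyl]-4,5-dimethoxyphenyl]methanol, racemic at the carbinol | COC(OC)/C=C(/CO[Si](C)(C)C(C)(C)C)Cc1cc(OC)c(OC)cc1C(O)c1ccc(O[Si](C)(C)C(C)(C)C)c(OC)c1 | intermediate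
14 | 4-[hydroxy[2-[(E)-2-[(tert-butyldimethylsilyloxy)methyl]-4,4-dimethoxybut-2-enyl]-4,5-dimethoxyphenyl]methyl]-2-methoxyphenol, racemic at the carbinol (formed in the flask) | COC(OC)/C=C(/CO[Si](C)(C)C(C)(C)C)Cc1cc(OC)c(OC)cc1C(O)c1ccc(O)c(OC)c1 | intermediate
15 | (E)-3-[(tert-butyldimethylsilyloxy)methyl]-4-[2-[hydroxy(4-hydroxy-3-methoxyphenyl)methyl]-4,5-dimethoxyphenyl]but-2-enal, racemic at the carbinol | O=C/C=C(/CO[Si](C)(C)C(C)(C)C)Cc1cc(OC)c(OC)cc1C(O)c1ccc(O)c(OC)c1 | intermediate
16 | dienamine of 15 with the (R)-catalyst, (1E,3E)-configured with C2 and the arene cis on C3=C4, carrying the para-quinone methide in place of the benzhydrol (formed in the flask) | C[Si](C)(C)OC(c1ccccc1)(c1ccccc1)[C@H]1CCCN1/C=C/C(CO[Si](C)(C)C(C)(C)C)=C\c1cc(OC)c(OC)cc1C=C1C=CC(=O)C(OC)=C1 | intermediate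
17 | (1S,2R)-3-[(tert-butyldimethylsilyloxy)methyl]-1-(4-hydroxy-3-methoxyphenyl)-6,7-dimethoxy-1,2-dihydronaphthalene-2-carbaldehyde | COc1cc([C@H]2c3cc(OC)c(OC)cc3C=C(CO[Si](C)(C)C(C)(C)C)[C@@H]2C=O)ccc1O | intermediate
18 | [(1S,2R)-3-[(tert-butyldimethylsilyloxy)methyl]-1-(4-hydroxy-3-methoxyphenyl)-6,7-dimethoxy-1,2-dihydronaphthalen-2-yl]methanol | COc1cc([C@H]2c3cc(OC)c(OC)cc3C=C(CO[Si](C)(C)C(C)(C)C)[C@@H]2CO)ccc1O | intermediate
19 | (1S,2R)-3-[(tert-butyldimethylsilyloxy)methyl]-2-[(tert-butyldiphenylsilyloxy)methyl]-1-[4-(tert-butyldiphenylsilyloxy)-3-methoxyphenyl]-6,7-dimethoxy-1,2-dihydronaphthalene | COc1cc([C@H]2c3cc(OC)c(OC)cc3C=C(CO[Si](C)(C)C(C)(C)C)[C@@H]2CO[Si](c2ccccc2)(c2ccccc2)C(C)(C)C)ccc1O[Si](c1ccccc1)(c1ccccc1)C(C)(C)C | intermediate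
20 | [(1S,2R)-2-[(tert-butyldiphenylsilyloxy)methyl]-1-[4-(tert-butyldiphenylsilyloxy)-3-methoxyphenyl]-6,7-dimethoxy-1,2-dihydronaphthalen-3-yl]methanol | COc1cc([C@H]2c3cc(OC)c(OC)cc3C=C(CO)[C@@H]2CO[Si](c2ccccc2)(c2ccccc2)C(C)(C)C)ccc1O[Si](c1ccccc1)(c1ccccc1)C(C)(C)C | intermediate
21 | (1S,2R)-2-[(tert-butyldiphenylsilyloxy)methyl]-1-[4-(tert-butyldiphenylsilyloxy)-3-methoxyphenyl]-6,7-dimethoxy-1,2-dihydronaphthalene-3-carbaldehyde | COc1cc([C@H]2c3cc(OC)c(OC)cc3C=C(C=O)[C@@H]2CO[Si](c2ccccc2)(c2ccccc2)C(C)(C)C)ccc1O[Si](c1ccccc1)(c1ccccc1)C(C)(C)C | intermediate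
22 | (1S,2R)-1-(4-hydroxy-3-methoxyphenyl)-2-(hydroxymethyl)-6,7-dimethoxy-1,2-dihydronaphthalene-3-carbaldehyde, equally (3R,4S)-4-(4-hydroxy-3-methoxyphenyl)-3-(hydroxymethyl)-6,7-dimethoxy-3,4-dihydronaphthalene-2-carbaldehyde | COc1cc([C@H]2c3cc(OC)c(OC)cc3C=C(C=O)[C@@H]2CO)ccc1O | target

**Totals**

Total steps: 14. Longest linear sequence: 13 (steps 1–5 and 7–14; step 6 is the only branch).

**Steps most likely to fail**

Step 9. The cyclisation may fail through γ-deprotonation on the silyloxymethyl side, through intermolecular capture of the quinone methide (oligomerisation), or through weak facial control at C2 or weak trans relay to C1. The fallback forms the same C1–C2 bond by known silyl enol ether chemistry and obtains the enantiomer by resolution. It sets out from 15. Exhaustive silylation with TBSOTf/Et3N (CH2Cl2, –78 to 0 °C) should give the O,O-disilylated 1-silyloxydiene F1. BF3·OEt2 in CH2Cl2 at –78 °C ionises the benzhydryl silyl ether, and the tethered silyl dienol ether closes the ring at its α-carbon in an intramolecular Mukaiyama-type SN1 alkylation, giving the racemic trans O-silyl aldehyde F2. NaBH4 in MeOH followed by K2CO3 in the same flask reduces the aldehyde and cleaves the aryl silyl ether to the racemic alcohol F3. Preparative chromatography on a chiral stationary phase then gives the (1S,2R)-enantiomer, which is 18; the other enantiomer is discarded.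

Step 8. The acid needed to hydrolyse the acetal may also ionise the free-phenol benzhydrol and start intermolecular phenol–quinone methide coupling, or may erode the alkyl TBS ether. The fallback avoids both the acetal and any acid before the key step. It sets out from 7. Treatment with n-BuLi (2.1 equiv, THF, –78 °C; alkoxide formation, then bromine–lithium exchange) and addition of 11 should give the benzhydrol/allylic alcohol diol F4. Aerobic Cu(I)/bipyridine/TEMPO/N-methylimidazole oxidation in MeCN, selective for primary over secondary alcohols, should give the enal with the phenol still silylated, F5. Brief exposure to TBAF/AcOH (1 equiv, THF, 0 °C) removes only the aryl silyl ether and returns to the route at 15.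

Step 3. The benzylzinc reagent may be lost to Wurtz homocoupling during zinc insertion or to protonolysis by the free hydroxyl, or palladium may insert into the aryl bromide. The fallback inverts the polarity of the coupling. It sets out from 4. Miyaura borylation (B2pin2, PdCl2(dppf), KOPh, toluene, 50 °C) should give the alkenyl pinacol boronate F6. Suzuki–Miyaura coupling of F6 with the benzyl bromide 5 (Pd(PPh3)4, K3PO4, THF/H2O, 60 °C), in which oxidative addition occurs at the benzylic C–Br bond, returns to the route at 7.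

**Further compounds**

F1 | step 9 | (1E)-1-(tert-butyldimethylsilyloxy)-3-[(tert-butyldimethylsilyloxy)methyl]-4-[2-[(tert-butyldimethylsilyloxy)[4-(tert-butyldimethylsilyloxy)-3-methoxyphenyl]methyl]-4,5-dimethoxyphenyl]buta-1,3-diene (3,4-geometry not defined, racemic) | CC(C)(C)[Si](C)(C)O/C=C/C(CO[Si](C)(C)C(C)(C)C)=Cc1cc(OC)c(OC)cc1C(O[Si](C)(C)C(C)(C)C)c1ccc(O[Si](C)(C)C(C)(C)C)c(OC)c1
F2 | step 9 | racemic trans-3-[(tert-butyldimethylsilyloxy)methyl]-1-[4-(tert-butyldimethylsilyloxy)-3-methoxyphenyl]-6,7-dimethoxy-1,2-dihydronaphthalene-2-carbaldehyde (both enantiomers) | COc1cc([C@H]2c3cc(OC)c(OC)cc3C=C(CO[Si](C)(C)C(C)(C)C)[C@@H]2C=O)ccc1O[Si](C)(C)C(C)(C)C.COc1cc([C@@H]2c3cc(OC)c(OC)cc3C=C(CO[Si](C)(C)C(C)(C)C)[C@H]2C=O)ccc1O[Si](C)(C)C(C)(C)C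
F3 | step 9 | racemic trans-[3-[(tert-butyldimethylsilyloxy)methyl]-1-(4-hydroxy-3-methoxyphenyl)-6,7-dimethoxy-1,2-dihydronaphthalen-2-yl]methanol (both enantiomers) | COc1cc([C@H]2c3cc(OC)c(OC)cc3C=C(CO[Si](C)(C)C(C)(C)C)[C@@H]2CO)ccc1O.COc1cc([C@@H]2c3cc(OC)c(OC)cc3C=C(CO[Si](C)(C)C(C)(C)C)[C@H]2CO)ccc1O
F4 | step 8 | (E)-3-[(tert-butyldimethylsilyloxy)methyl]-4-[2-[[4-(tert-butyldimethylsilyloxy)-3-methoxyphenyl](hydroxy)methyl]-4,5-dimethoxyphenyl]but-2-en-1-ol (racemic carbinol) | OC/C=C(/CO[Si](C)(C)C(C)(C)C)Cc1cc(OC)c(OC)cc1C(O)c1ccc(O[Si](C)(C)C(C)(C)C)c(OC)c1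
F5 | step 8 | (E)-3-[(tert-butyldimethylsilyloxy)methyl]-4-[2-[[4-(tert-butyldimethylsilyloxy)-3-methoxyphenyl](hydroxy)methyl]-4,5-dimethoxyphenyl]but-2-enal (racemic carbinol) | O=C/C=C(/CO[Si](C)(C)C(C)(C)C)Cc1cc(OC)c(OC)cc1C(O)c1ccc(O[Si](C)(C)C(C)(C)C)c(OC)c1
F6 | step 3 | (E)-4-(tert-butyldimethylsilyloxy)-3-(4,4,5,5-tetramethyl-1,3,2-dioxaborolan-2-yl)but-2-en-1-ol | OC/C=C(\B1OC(C)(C)C(C)(C)O1)CO[Si](C)(C)C(C)(C)C
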